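## Retrosynthetic overview

1. Last C–C bond: Stille coupling of a core (E)-vinylstannane with the (2E,4E)-5-bromodienamide of 2-amino-3-hydroxycyclopent-2-enone (lower chain, made separately).
2. Upper chain: enamide C–N bond from a 2-iodo epoxy-enone and (2E,4R)-4-methyloct-2-enamide (Evans methylation, Wittig) by copper-catalysed amidation.
3. Oxirane: substrate-controlled nucleophilic epoxidation of a 4-silyloxy-4-alkynylcyclohex-2-enone, anti to the silyloxy group; then Saegusa oxidation and α-iodination on the other flank.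
4. Cyclohexenone ring: intramolecular aldol condensation of an acyclic 5-oxo-aldehyde (methyl ketone onto a non-enolisable α-silyloxy aldehyde).
5. The quaternary carbinol is set before cyclisation by Sharpless epoxidation of a 2-alkynyl allylic alcohol and opening with an acetone aza-enolate. Ring order: cyclohexenone (aldol), then oxirane; the cyclopentenone ring is bought.

Assumption: the structure is taken exactly as the SMILES gives it, i.e. a (4R)-methyl group in the octenoyl chain and a (1S,5R,6R)-7-oxabicyclo[4.1.0]heptenone core whose tertiary hydroxyl lies on the face opposite the oxirane oxygen.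

## Route

**Upper chain (fragment A)**

Step 1
Reactants: 1 (4R)-4-benzyl-1,3-oxazolidin-2-one; 2 hexanoyl chloride
Product: 3 (4R)-4-benzyl-3-hexanoyl-1,3-oxazolidin-2-one
Conditions: Et3N, DMAP (cat.), CH2Cl2, 0 °C to rt
Reagents that add atoms: none
Why: DMAP-catalysed N-acylation of the Evans auxiliary by the acid chloride leaves the auxiliary stereocentre untouched.

Step 2
Reactants: 3 (4R)-4-benzyl-3-hexanoyl-1,3-oxazolidin-2-one
Product: 5 (4R)-4-benzyl-3-[(2R)-2-methylhexanoyl]-1,3-oxazolidin-2-one, via sodium Z-enolate 4 (not isolated)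
Conditions: NaN(SiMe3)2, THF, −78 °C; MeI, −78 to −40 °C
Reagents that add atoms: iodomethane, CI
Why: Evans asymmetric alkylation, in which the chelated Z-enolate is methylated on the face opposite the benzyl group and so sets the (2R) centre (minor diastereomer removed by chromatography).

Step 3
Reactants: 5 (4R)-4-benzyl-3-[(2R)-2-methylhexanoyl]-1,3-oxazolidin-2-one
Product: 6 (2R)-2-methylhexan-1-ol
Conditions: LiBH4, H2O (1 equiv), Et2O, 0 °C
Reagents that add atoms: none
Why: Reductive cleavage of the imide by LiBH4 releases the primary alcohol without touching the α-stereocentre and returns the auxiliary.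

Step 4
Reactants: 6 (2R)-2-methylhexan-1-ol
Product: 7 (2R)-2-methylhexanal
Conditions: TEMPO (1 mol%), KBr (10 mol%), NaOCl, NaHCO3, CH2Cl2/H2O, 0 °C; used at once
Reagents that add atoms: none
Why: Anelli (TEMPO/hypochlorite) oxidation stops at the aldehyde and is fast and buffered, so the α-stereocentre does not epimerise.

Step 5
Reactants: 7 (2R)-2-methylhexanal; 8 (carbamoylmethylene)triphenylphosphorane
Product: 9 (2E,4R)-4-methyloct-2-enamide
Conditions: CH2Cl2, rt to 40 °C
Reagents that add atoms: none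
Why: Wittig olefination with a stabilised ylide gives the (E)-enamide under neutral conditions that keep C-4 intact.

**Lower chain (fragment C)**

Step 6
Reactants: 10 pyridine–sulfur trioxide complex
Product: 11 glutaconaldehyde potassium salt
Conditions: KOH (aq.), −20 °C then 40 °C
Reagents that add atoms: potassium hydroxide, [K+].[OH-]
Why: Zincke-type ring opening of the N-sulfonatopyridinium by hydroxide and hydrolysis of the N-sulfonyl imine give the all-trans dienolate.

Step 7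
Reactants: 11 glutaconaldehyde potassium salt
Product: 12 (2E,4E)-5-bromopenta-2,4-dienal
Conditions: Ph3PBr2, CH2Cl2, 0 °C to rt
Reagents that add atoms: dibromotriphenylphosphorane, BrP(Br)(c1ccccc1)(c1ccccc1)c1ccccc1
Why: The enolate oxygen is activated as an oxyphosphonium and displaced by bromide through addition–elimination on the vinylogous formyl system, and the product settles as the (2E,4E) isomer.

Step 8
Reactants: 12 (2E,4E)-5-bromopenta-2,4-dienal
Product: 13 (2E,4E)-5-bromopenta-2,4-dienoic acid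
Conditions: NaClO2, NaH2PO4, 2-methylbut-2-ene, t-BuOH/H2O, rt
Reagents that add atoms: sodium chlorite, [Na+].[O-]Cl=O
Why: Pinnick oxidation converts the enal to the acid without touching the vinyl bromide or the alkene geometry.

Step 9
Reactants: 14 cyclopentane-1,3-dione
Product: 15 3-hydroxy-2-nitrocyclopent-2-en-1-one
Conditions: HNO3 (fuming), Et2O, 0 °C to rt
Reagents that add atoms: nitric acid, O[N+](=O)[O-]
Why: Electrophilic nitration of the fully enolised 1,3-dione at its nucleophilic C-2.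

Step 10
Reactants: 15 3-hydroxy-2-nitrocyclopent-2-en-1-one
Product: 16 2-amino-3-hydroxycyclopent-2-en-1-one hydrochloride
Conditions: H2 (1 atm), 10% Pd on carbon, HCl (1.1 equiv), EtOH, rt
Reagents that add atoms: hydrogen chloride, Cl
Why: Catalytic hydrogenation of the nitro group, with the amine trapped as its hydrochloride to stop self-condensation.

Step 11
Reactants: 13 (2E,4E)-5-bromopenta-2,4-dienoic acid; 16 2-amino-3-hydroxycyclopent-2-en-1-one hydrochloride
Product: 18 (2E,4E)-5-bromo-N-(2-hydroxy-5-oxocyclopent-1-en-1-yl)penta-2,4-dienamide, via acid chloride 17 (not isolated)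
Conditions: (COCl)2, DMF (cat.), CH2Cl2, 0 °C; then 16, Et3N, THF/DMF, 0 °C to rt
Reagents that add atoms: none
Why: Amide formation through the acid chloride, where N-acylation of the aminoenolone is favoured and any O-acyl isomer transfers to nitrogen.

**Core and endgame**

Step 12
Reactants: 19 2-bromoprop-2-en-1-ol; 20 ethynyl(triethyl)silane
Product: 21 2-methylidene-4-(triethylsilyl)but-3-yn-1-ol
Conditions: Pd(PPh3)2Cl2 (2 mol%), CuI (4 mol%), Et3N, THF, rt
Reagents that add atoms: none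
Why: Sonogashira coupling of the vinyl bromide with the terminal alkyne.

Step 13
Reactants: 21 2-methylidene-4-(triethylsilyl)but-3-yn-1-ol
Product: 22 [(2S)-2-[(triethylsilyl)ethynyl]oxiran-2-yl]methanol
Conditions: Ti(OiPr)4 (10 mol%), L-(+)-diethyl tartrate (12 mol%), t-BuOOH, 4 Å molecular sieves, CH2Cl2, −20 °C
Reagents that add atoms: tert-butyl hydroperoxide, CC(C)(C)OO
Why: Sharpless asymmetric epoxidation, in which the L-(+)-tartrate complex delivers oxygen to one face of the 2-substituted allylic alcohol and gives the (S)-epoxy alcohol, the future quaternary carbinol.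

Step 14
Reactants: 22 [(2S)-2-[(triethylsilyl)ethynyl]oxiran-2-yl]methanol
Product: 23 triethyl{[(2R)-2-[(triethylsilyl)ethynyl]oxiran-2-yl]methoxy}silane
Conditions: Et3SiCl, imidazole, CH2Cl2, 0 °C
Reagents that add atoms: chlorotriethylsilane, CC[Si](Cl)(CC)CC
Why: Silylation blocks the primary alcohol of this 2,2-disubstituted glycidol in the basic next step (the descriptor changes only through ligand priority).

Step 15
Reactants: 23 triethyl{[(2R)-2-[(triethylsilyl)ethynyl]oxiran-2-yl]methoxy}silane; 24 acetone N,N-dimethylhydrazone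
Product: 26 (3S)-6-(dimethylhydrazinylidene)-1-(triethylsilyl)-3-{[(triethylsilyl)oxy]methyl}hept-1-yn-3-ol, via lithium aza-enolate 25 (not isolated)
Conditions: n-BuLi, THF, −78 to 0 °C; then 23, 0 °C to rt; H2O
Reagents that add atoms: none
Why: Corey–Enders aza-enolate alkylation, in which the hard nucleophile opens the epoxide by SN2 attack at the unsubstituted CH2 so that the C–O bond of the stereocentre is never broken.

Step 16
Reactants: 26 (3S)-6-(dimethylhydrazinylidene)-1-(triethylsilyl)-3-{[(triethylsilyl)oxy]methyl}hept-1-yn-3-ol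
Product: 27 N,N-dimethylhydrazone of (5S)-5-[(triethylsilyl)ethynyl]-5,6-bis[(triethylsilyl)oxy]hexan-2-one
Conditions: Et3SiOTf, 2,6-lutidine, CH2Cl2, −78 to 0 °C
Reagents that add atoms: triethylsilyl trifluoromethanesulfonate, CC[Si](CC)(CC)OS(=O)(=O)C(F)(F)F
Why: Silyl triflate silylation of the hindered tertiary propargylic alcohol, giving the bulky ether that later steers the epoxidation.

Step 17
Reactants: 27 N,N-dimethylhydrazone of (5S)-5-[(triethylsilyl)ethynyl]-5,6-bis[(triethylsilyl)oxy]hexan-2-one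
Product: 28 (5S)-5-[(triethylsilyl)ethynyl]-5,6-bis[(triethylsilyl)oxy]hexan-2-one
Conditions: CuCl2, THF/pH 7 phosphate buffer, rt
Reagents that add atoms: water, O
Why: Copper-assisted hydrolysis of the dimethylhydrazone at neutral pH frees the methyl ketone without cleaving the silyl ethers.

Step 18
Reactants: 28 (5S)-5-[(triethylsilyl)ethynyl]-5,6-bis[(triethylsilyl)oxy]hexan-2-one
Product: 29 (2S)-5-oxo-2-[(triethylsilyl)ethynyl]-2-[(triethylsilyl)oxy]hexanal
Conditions: (COCl)2, DMSO, CH2Cl2, −78 to −30 °C; Et3N, −78 °C to rt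
Reagents that add atoms: none
Why: Under Swern conditions a primary triethylsilyl ether is cleaved and oxidised to the aldehyde in one operation while the tertiary silyl ether and the alkynylsilane survive.

Step 19
Reactants: 29 (2S)-5-oxo-2-[(triethylsilyl)ethynyl]-2-[(triethylsilyl)oxy]hexanal
Product: 31 (4R)-4-[(triethylsilyl)ethynyl]-4-[(triethylsilyl)oxy]cyclohex-2-en-1-one, via aldol adduct 30 (not isolated)
Conditions: pyrrolidine (0.3 equiv), AcOH (0.3 equiv), toluene, rt to 50 °C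
Reagents that add atoms: none
Why: Intramolecular aldol condensation under enamine catalysis, in which only the methyl-side enamine can reach the non-enolisable aldehyde through a six-membered transition state and dehydration gives the enone without involving the quaternary centre.

Step 20
Reactants: 31 (4R)-4-[(triethylsilyl)ethynyl]-4-[(triethylsilyl)oxy]cyclohex-2-en-1-one
Product: 32 (1S,5S,6R)-5-[(triethylsilyl)ethynyl]-5-[(triethylsilyl)oxy]-7-oxabicyclo[4.1.0]heptan-2-one
Conditions: t-BuOOH, DBU, CH2Cl2, 0 °C to rt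
Reagents that add atoms: tert-butyl hydroperoxide, CC(C)(C)OO
Why: Weitz–Scheffer nucleophilic epoxidation, in which the peroxide anion adds to the β-carbon anti to the adjacent silyloxy group (as with 4-silyloxycyclohexenones), so the oxirane oxygen ends up cis to the slim alkyne and trans to the C–O bond, setting both oxirane carbons.

Step 21
Reactants: 32 (1S,5S,6R)-5-[(triethylsilyl)ethynyl]-5-[(triethylsilyl)oxy]-7-oxabicyclo[4.1.0]heptan-2-one
Product: 34 (1S,5S,6R)-5-[(triethylsilyl)ethynyl]-5-[(triethylsilyl)oxy]-7-oxabicyclo[4.1.0]hept-3-en-2-one, via silyl enol ether 33 (not isolated)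
Conditions: LiN(SiMe3)2, Me3SiCl, THF, −78 °C; then Pd(OAc)2 (1.1 equiv), MeCN, rt
Reagents that add atoms: none
Why: Saegusa–Ito oxidation, regiospecific because only the CH2 flank of the ketone can enolise (the other α-carbon is the oxirane).

Step 22
Reactants: 34 (1S,5S,6R)-5-[(triethylsilyl)ethynyl]-5-[(triethylsilyl)oxy]-7-oxabicyclo[4.1.0]hept-3-en-2-one
Product: 35 (1S,5S,6R)-3-iodo-5-[(triethylsilyl)ethynyl]-5-[(triethylsilyl)oxy]-7-oxabicyclo[4.1.0]hept-3-en-2-one
Conditions: I2, pyridine, CH2Cl2, 0 °C to rt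
Reagents that add atoms: iodine, II
Why: Johnson α-iodination of the enone (conjugate addition of pyridine, iodination, elimination), a reaction known to work on epoxy-enones.

Step 23
Reactants: 35 (1S,5S,6R)-3-iodo-5-[(triethylsilyl)ethynyl]-5-[(triethylsilyl)oxy]-7-oxabicyclo[4.1.0]hept-3-en-2-one; 9 (2E,4R)-4-methyloct-2-enamide
Product: 36 (2E,4R)-4-methyl-N-{(1S,5S,6R)-2-oxo-5-[(triethylsilyl)ethynyl]-5-[(triethylsilyl)oxy]-7-oxabicyclo[4.1.0]hept-3-en-3-yl}oct-2-enamide
Conditions: CuI (10 mol%), MeNHCH2CH2NHMe (20 mol%), Cs2CO3, toluene, 50–60 °C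
Reagents that add atoms: none
Why: Buchwald–Goldberg copper-catalysed amidation of the vinyl iodide by the primary amide, on a substrate that has no enolisable hydrogen and whose alkyne is masked.

Step 24
Reactants: 36 (2E,4R)-4-methyl-N-{(1S,5S,6R)-2-oxo-5-[(triethylsilyl)ethynyl]-5-[(triethylsilyl)oxy]-7-oxabicyclo[4.1.0]hept-3-en-3-yl}oct-2-enamide
Product: 37 (2E,4R)-N-[(1S,5S,6R)-5-ethynyl-5-hydroxy-2-oxo-7-oxabicyclo[4.1.0]hept-3-en-3-yl]-4-methyloct-2-enamide
Conditions: Bu4NF, AcOH (1:1), THF, 0 °C to rt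
Reagents that add atoms: none
Why: Fluoride cleaves both the O–Si and the alkynyl C–Si bond, and the acetic acid buffer keeps the trans-epoxy alcohol from Payne rearrangement.

Step 25
Reactants: 37 (2E,4R)-N-[(1S,5S,6R)-5-ethynyl-5-hydroxy-2-oxo-7-oxabicyclo[4.1.0]hept-3-en-3-yl]-4-methyloct-2-enamide
Product: 38 (2E,4R)-N-{(1S,5S,6R)-5-hydroxy-2-oxo-5-[(E)-2-(tributylstannyl)ethenyl]-7-oxabicyclo[4.1.0]hept-3-en-3-yl}-4-methyloct-2-enamide
Conditions: Bu3SnH (slow addition), Pd(PPh3)2Cl2 (3 mol%), THF, 0 °C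
Reagents that add atoms: tributyltin hydride, CCCC[SnH](CCCC)CCCC
Why: Palladium-catalysed syn-hydrostannation of the terminal alkyne, with the bulky tertiary carbinol sending tin to the terminal carbon to give the (E)-vinylstannane.

Step 26
Reactants: 38 (2E,4R)-N-{(1S,5S,6R)-5-hydroxy-2-oxo-5-[(E)-2-(tributylstannyl)ethenyl]-7-oxabicyclo[4.1.0]hept-3-en-3-yl}-4-methyloct-2-enamide; 18 (2E,4E)-5-bromo-N-(2-hydroxy-5-oxocyclopent-1-en-1-yl)penta-2,4-dienamide
Product: 39 (2E,4R)-N-[(1S,5R,6R)-5-hydroxy-5-{(1E,3E,5E)-7-[(2-hydroxy-5-oxocyclopent-1-en-1-yl)amino]-7-oxohepta-1,3,5-trien-1-yl}-2-oxo-7-oxabicyclo[4.1.0]hept-3-en-3-yl]-4-methyloct-2-enamide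
Conditions: Pd2(dba)3 (5 mol%), AsPh3 (20 mol%), DMF, rt, dark
Reagents that add atoms: none
Why: Stille coupling proceeds with retention of both alkene geometries to give the (E,E,E)-triene under neutral conditions that the epoxy-quinol, the enamide and the free enol tolerate.

## Compound list

1 | (4R)-4-benzyl-1,3-oxazolidin-2-one | O=C1N[C@H](Cc2ccccc2)CO1 | starting material
2 | hexanoyl chloride | CCCCCC(Cl)=O | starting material
3 | (4R)-4-benzyl-3-hexanoyl-1,3-oxazolidin-2-one | CCCCCC(=O)N1[C@H](Cc2ccccc2)COC1=O | intermediate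
4 | sodium (Z)-enolate of 3 | CCCC/C=C(\[O-])N1[C@H](Cc2ccccc2)COC1=O.[Na+] | intermediate (not isolated)
5 | (4R)-4-benzyl-3-[(2R)-2-methylhexanoyl]-1,3-oxazolidin-2-one | CCCC[C@@H](C)C(=O)N1[C@H](Cc2ccccc2)COC1=O | intermediate
6 | (2R)-2-methylhexan-1-ol | CCCC[C@@H](C)CO | intermediate
7 | (2R)-2-methylhexanal | CCCC[C@@H](C)C=O | intermediate
8 | (carbamoylmethylene)triphenylphosphorane | NC(=O)C=P(c1ccccc1)(c1ccccc1)c1ccccc1 | starting material
9 | (2E,4R)-4-methyloct-2-enamide | CCCC[C@@H](C)/C=C/C(N)=O | intermediate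
10 | pyridine–sulfur trioxide complex | [O-]S(=O)(=O)[n+]1ccccc1 | starting material
11 | glutaconaldehyde potassium salt | [K+].[O-]/C=C/C=C/C=O | intermediate
12 | (2E,4E)-5-bromopenta-2,4-dienal | Br/C=C/C=C/C=O | intermediate
13 | (2E,4E)-5-bromopenta-2,4-dienoic acid | Br/C=C/C=C/C(O)=O | intermediate
14 | cyclopentane-1,3-dione | O=C1CCC(=O)C1 | starting material
15 | 3-hydroxy-2-nitrocyclopent-2-en-1-one (enol of 2-nitrocyclopentane-1,3-dione) | O=C1CCC(O)=C1[N+](=O)[O-] | intermediate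
16 | 2-amino-3-hydroxycyclopent-2-en-1-one hydrochloride | NC1=C(O)CCC1=O.Cl | intermediate
17 | (2E,4E)-5-bromopenta-2,4-dienoyl chloride | Br/C=C/C=C/C(Cl)=O | intermediate (not isolated)
18 | (2E,4E)-5-bromo-N-(2-hydroxy-5-oxocyclopent-1-en-1-yl)penta-2,4-dienamide | Br/C=C/C=C/C(=O)NC1=C(O)CCC1=O | intermediate
19 | 2-bromoprop-2-en-1-ol | C=C(Br)CO | starting material
20 | ethynyl(triethyl)silane | C#C[Si](CC)(CC)CC | starting material
21 | 2-methylidene-4-(triethylsilyl)but-3-yn-1-ol | C=C(CO)C#C[Si](CC)(CC)CC | intermediate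
22 | [(2S)-2-[(triethylsilyl)ethynyl]oxiran-2-yl]methanol | OC[C@@]1(C#C[Si](CC)(CC)CC)CO1 | intermediate
23 | triethyl{[(2R)-2-[(triethylsilyl)ethynyl]oxiran-2-yl]methoxy}silane | CC[Si](CC)(CC)OC[C@@]1(C#C[Si](CC)(CC)CC)CO1 | intermediate
24 | acetone N,N-dimethylhydrazone | CC(C)=NN(C)C | starting material
25 | lithium aza-enolate of 24 | [Li]N(N(C)C)C(C)=C | intermediate (not isolated)
26 | (3S)-6-(dimethylhydrazinylidene)-1-(triethylsilyl)-3-{[(triethylsilyl)oxy]methyl}hept-1-yn-3-ol | CC(=NN(C)C)CC[C@](O)(C#C[Si](CC)(CC)CC)CO[Si](CC)(CC)CC | intermediate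
27 | N,N-dimethylhydrazone of (5S)-5-[(triethylsilyl)ethynyl]-5,6-bis[(triethylsilyl)oxy]hexan-2-one | CC(=NN(C)C)CC[C@](O[Si](CC)(CC)CC)(C#C[Si](CC)(CC)CC)CO[Si](CC)(CC)CC | intermediate
28 | (5S)-5-[(triethylsilyl)ethynyl]-5,6-bis[(triethylsilyl)oxy]hexan-2-one | CC(=O)CC[C@](O[Si](CC)(CC)CC)(C#C[Si](CC)(CC)CC)CO[Si](CC)(CC)CC | intermediate
29 | (2S)-5-oxo-2-[(triethylsilyl)ethynyl]-2-[(triethylsilyl)oxy]hexanal | CC(=O)CC[C@](O[Si](CC)(CC)CC)(C#C[Si](CC)(CC)CC)C=O | intermediate
30 | (4S)-3-hydroxy-4-[(triethylsilyl)ethynyl]-4-[(triethylsilyl)oxy]cyclohexan-1-one (both C-3 epimers) | O=C1CC[C@](O[Si](CC)(CC)CC)(C#C[Si](CC)(CC)CC)C(O)C1 | intermediate (not isolated)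
31 | (4R)-4-[(triethylsilyl)ethynyl]-4-[(triethylsilyl)oxy]cyclohex-2-en-1-one | O=C1CC[C@](O[Si](CC)(CC)CC)(C#C[Si](CC)(CC)CC)C=C1 | intermediate
32 | (1S,5S,6R)-5-[(triethylsilyl)ethynyl]-5-[(triethylsilyl)oxy]-7-oxabicyclo[4.1.0]heptan-2-one | C1C[C@](O[Si](CC)(CC)CC)(C#C[Si](CC)(CC)CC)[C@@H]2O[C@@H]2C1=O | intermediate
33 | {[(1S,5S,6R)-5-[(triethylsilyl)ethynyl]-5-[(triethylsilyl)oxy]-7-oxabicyclo[4.1.0]hept-2-en-2-yl]oxy}trimethylsilane | C1[C@](O[Si](CC)(CC)CC)(C#C[Si](CC)(CC)CC)[C@@H]2O[C@@H]2C(O[Si](C)(C)C)=C1 | intermediate (not isolated)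
34 | (1S,5S,6R)-5-[(triethylsilyl)ethynyl]-5-[(triethylsilyl)oxy]-7-oxabicyclo[4.1.0]hept-3-en-2-one | C1=C[C@](O[Si](CC)(CC)CC)(C#C[Si](CC)(CC)CC)[C@@H]2O[C@@H]2C1=O | intermediate
35 | (1S,5S,6R)-3-iodo-5-[(triethylsilyl)ethynyl]-5-[(triethylsilyl)oxy]-7-oxabicyclo[4.1.0]hept-3-en-2-one | IC1=C[C@](O[Si](CC)(CC)CC)(C#C[Si](CC)(CC)CC)[C@@H]2O[C@@H]2C1=O | intermediate
36 | (2E,4R)-4-methyl-N-{(1S,5S,6R)-2-oxo-5-[(triethylsilyl)ethynyl]-5-[(triethylsilyl)oxy]-7-oxabicyclo[4.1.0]hept-3-en-3-yl}oct-2-enamide | CCCC[C@@H](C)/C=C/C(=O)NC1=C[C@](O[Si](CC)(CC)CC)(C#C[Si](CC)(CC)CC)[C@@H]2O[C@@H]2C1=O | intermediate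
37 | (2E,4R)-N-[(1S,5S,6R)-5-ethynyl-5-hydroxy-2-oxo-7-oxabicyclo[4.1.0]hept-3-en-3-yl]-4-methyloct-2-enamide | CCCC[C@@H](C)/C=C/C(=O)NC1=C[C@](O)(C#C)[C@@H]2O[C@@H]2C1=O | intermediate
38 | (2E,4R)-N-{(1S,5S,6R)-5-hydroxy-2-oxo-5-[(E)-2-(tributylstannyl)ethenyl]-7-oxabicyclo[4.1.0]hept-3-en-3-yl}-4-methyloct-2-enamide | CCCC[C@@H](C)/C=C/C(=O)NC1=C[C@](O)(/C=C/[Sn](CCCC)(CCCC)CCCC)[C@@H]2O[C@@H]2C1=O | intermediate
39 | (2E,4R)-N-[(1S,5R,6R)-5-hydroxy-5-{(1E,3E,5E)-7-[(2-hydroxy-5-oxocyclopent-1-en-1-yl)amino]-7-oxohepta-1,3,5-trien-1-yl}-2-oxo-7-oxabicyclo[4.1.0]hept-3-en-3-yl]-4-methyloct-2-enamide | CCCC[C@@H](C)/C=C/C(=O)NC1=C[C@](O)(/C=C/C=C/C=C/C(=O)NC2=C(O)CCC2=O)[C@@H]2O[C@@H]2C1=O | target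

## Step count and risks

Total step count: 26 (fragment A: steps 1–5; fragment C: steps 6–11; core and endgame: steps 12–26).
Longest linear sequence: 15 steps (steps 12–26, from 19 to 39).

**Three steps most likely to fail**

Step 20 (facial selectivity of the epoxidation, and slow peroxide attack at a β-carbon next to a quaternary centre). The fallback sets out from 31 and comes back at 32. It replaces the nucleophilic peroxide by osmylation, whose preference for the face anti to an allylic oxygen is independent of the enone electronics. Treating 31 with OsO4 (cat.) and N-methylmorpholine N-oxide in acetone/water gives the cis-diol (2S,3R,4S)-2,3-dihydroxy-4-[(triethylsilyl)ethynyl]-4-[(triethylsilyl)oxy]cyclohexan-1-one F1, both hydroxyls cis to the alkyne. Selective mesylation of the unhindered α-keto hydroxyl (MsCl, Et3N, −40 °C) gives (2S,3R,4S)-3-hydroxy-2-(methanesulfonyloxy)-4-[(triethylsilyl)ethynyl]-4-[(triethylsilyl)oxy]cyclohexan-1-one F2. LiBr in acetone displaces the α-keto mesylate with inversion to the trans-bromohydrin (2R,3S,4S)-2-bromo-3-hydroxy-4-[(triethylsilyl)ethynyl]-4-[(triethylsilyl)oxy]cyclohexan-1-one F3. K2CO3 then closes the oxirane from the C-3 alkoxide with a second inversion at C-2, which gives 32.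

Step 23 (copper-catalysed amidation on a base- and nucleophile-sensitive iodo epoxy-enone). The fallback sets out from 32 (through its enol silane 33) and comes back at 36, bypassing steps 21–23; nitrogen enters by condensation, not cross-coupling. Rubottom oxidation of 33 with dimethyldioxirane (acetone, −40 °C, mild acidic work-up) gives (1S,5S,6R)-3-hydroxy-5-[(triethylsilyl)ethynyl]-5-[(triethylsilyl)oxy]-7-oxabicyclo[4.1.0]heptan-2-one F4. Dess–Martin periodinane oxidises it to the 1,2-dione, which exists as the enol (1S,5S,6R)-3-hydroxy-5-[(triethylsilyl)ethynyl]-5-[(triethylsilyl)oxy]-7-oxabicyclo[4.1.0]hept-3-en-2-one F5. Warming F5 with amide 9 and pyridinium p-toluenesulfonate over 4 Å sieves in toluene adds the amide to the C-3 carbonyl and dehydrates toward C-4, giving 36.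

Step 25 (hydrostannation: Pd–H reduction of the enone, or tin going to the internal carbon). The fallback sets out from 37 and comes back at 39, replacing tin by silicon. Platinum-catalysed hydrosilylation of 37 with HSiMe2OEt (Pt2[(CH2=CHSiMe2)2O]3, P(t-Bu)3, THF) is alkyne-selective, syn and terminal-selective and gives (2E,4R)-N-{(1S,5S,6R)-5-[(E)-2-(ethoxydimethylsilyl)ethenyl]-5-hydroxy-2-oxo-7-oxabicyclo[4.1.0]hept-3-en-3-yl}-4-methyloct-2-enamide F6. Fluoride-promoted Hiyama–Denmark coupling of F6 with bromide 18 (Pd2(dba)3, Bu4NF, THF, rt) gives 39 directly.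

## Further compounds

F1 | step 20 | (2S,3R,4S)-2,3-dihydroxy-4-[(triethylsilyl)ethynyl]-4-[(triethylsilyl)oxy]cyclohexan-1-one | C1C[C@](O[Si](CC)(CC)CC)(C#C[Si](CC)(CC)CC)[C@H](O)[C@H](O)C1=O
F2 | step 20 | (2S,3R,4S)-3-hydroxy-2-(methanesulfonyloxy)-4-[(triethylsilyl)ethynyl]-4-[(triethylsilyl)oxy]cyclohexan-1-one | C1C[C@](O[Si](CC)(CC)CC)(C#C[Si](CC)(CC)CC)[C@H](O)[C@H](OS(C)(=O)=O)C1=O
F3 | step 20 | (2R,3S,4S)-2-bromo-3-hydroxy-4-[(triethylsilyl)ethynyl]-4-[(triethylsilyl)oxy]cyclohexan-1-one | C1C[C@](O[Si](CC)(CC)CC)(C#C[Si](CC)(CC)CC)[C@H](O)[C@@H](Br)C1=O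
F4 | step 23 | (1S,5S,6R)-3-hydroxy-5-[(triethylsilyl)ethynyl]-5-[(triethylsilyl)oxy]-7-oxabicyclo[4.1.0]heptan-2-one (C-3 epimers) | OC1C[C@](O[Si](CC)(CC)CC)(C#C[Si](CC)(CC)CC)[C@@H]2O[C@@H]2C1=O
F5 | step 23 | (1S,5S,6R)-3-hydroxy-5-[(triethylsilyl)ethynyl]-5-[(triethylsilyl)oxy]-7-oxabicyclo[4.1.0]hept-3-en-2-one | OC1=C[C@](O[Si](CC)(CC)CC)(C#C[Si](CC)(CC)CC)[C@@H]2O[C@@H]2C1=O
F6 | step 25 | (2E,4R)-N-{(1S,5S,6R)-5-[(E)-2-(ethoxydimethylsilyl)ethenyl]-5-hydroxy-2-oxo-7-oxabicyclo[4.1.0]hept-3-en-3-yl}-4-methyloct-2-enamide | CCCC[C@@H](C)/C=C/C(=O)NC1=C[C@](O)(/C=C/[Si](C)(C)OCC)[C@@H]2O[C@@H]2C1=O
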